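The leftover in the autumn flask, the drop in target still to come after its last reading, is what the options turn on.

| setting | autumn | summer | flask |
|---|---|---|---|
| substrate | 0.79 M | 0.40 M | 0.79 M |
| catalyst | 36 mM | 36 mM | 36 mM |
| temperature | 20 °C | 15 °C | 20 °C |
| remark | the very flask that is asked about, followed so far | run made earlier |  |
| time |  |  | 5.0 h |

- autumn (time / h: target / %, substrate / %): 1.00: 34.4, 36.0; 2.00: 24.1, 18.7; 3.00: 21.3, 15.3; 4.00: 19.0, 13.6; 5.00: 18.2, 10.1
- summer (time / min: target / %, substrate / %): 2.00: 2.7, 95.2; 4.00: 6.8, 92.7; 6.00: 10.2, 90.0; 12.0: 18.1, 80.4; 25.0: 30.0, 63.8

(scatter of a reading: 1 percentage point)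

- north-west: at 5.0 h add catalyst, 50.0% of the amount charged, then wait 10 h
- south-east: at 5.0 h take out 90% of the target then present, then wait 10 h
- south: change nothing and wait 10 h more
- north: at 5.0 h raise the temperature by 15 K, then wait 10 h

* target, in percent of the substrate first charged, at 5.0 h
* which option adds most target ("none" when 2 percentage points or less is all one gets) (north-west / south-east / south / north / none)
* target present, with what was taken out counted in, in percent of the substrate first charged, after north-west
* target present, with what was taken out counted in, in percent of the substrate first charged, after south

- removed target is counted in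
- the earlier runs were read with a standard deviation of 1 percentage point
- steps under discussion: substrate + catalyst <-> target + catalyst; target <-> isomer of the product A; isomer of the product A + catalyst <-> isomer of the product B + catalyst
- additions bring no volume worth counting

A gap to a resting point that shrinks by one factor per interval leaves the drops shrinking by that factor too. Two drops over equal intervals therefore give the factor, and the drops still to come add up to a short sum. The reckoning here takes c_target in the autumn run at 1.00 h, 3.00 h and 5.00 h:

factor = (21.3% − 18.2%) / (34.4% − 21.3%) = 0.237

gap left = (21.3% − 18.2%) × factor / (1 − factor) = 0.96 percentage points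

level = 18.2% − gap = 17.2%

half-life of the gap = 0.962 h

This resting level, the share of target at which the flask stops (its equilibrium share), is extrapolated from these three readings, each with a scatter of 1 point, and so it carries a scatter of about 1.9 points.

The ladder has three rungs. Substrate, down to 36.0% at 1.00 h, falls with a half-life near 0.678 h, shorter than that of the gap, so target first climbs and then sinks. The gap then shrinks, and by 5.0 h it is about the size of the scatter, so this reckoning keeps 18.2% for now. The wait of 10 h is far longer than 0.962 h, so south ends on the level. So does north-west, since catalyst stands on both sides of its steps. North moves the level by an amount these readings don't give. South-east takes out 16.4%, and the remainder rests at the same share: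

total = 16.4% + level × (1 − 16.4%) = 30.8%, a gain of 13 points

The forecast gives 18% for now, south-east as best, 5% after north-west and 7.5% after south, on the ground of a “slow catalysed drain”. It shares this reckoning's choice and differs on both waits.

The flask gives 18.9% at 5.0 h, 18.2% after north-west and 18.2% after south; south-east is best, adding 13 points. Left until 50.0 h, the flask holds 18.2% target. Set on the flask's own 18.9%, the level gives south-east a gain of 12 points.

    substrate + catalyst ⇌ target + catalyst, rate k1*[substrate]*[catalyst] forward; the back reaction follows from the equilibrium constant (K = 1.70, k = 0.760 L mol⁻¹ min⁻¹, Ea = 56.0 kJ mol⁻¹, ΔH = −60.0 kJ mol⁻¹)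
    target ⇌ isomer of the product A (K = 2.50, k = 0.0200 min⁻¹, Ea = 89.0 kJ mol⁻¹, ΔH = 13.0 kJ mol⁻¹)
    isomer of the product A + catalyst ⇌ isomer of the product B + catalyst, rate k3*[catalyst]*[isomer of the product A] forward; the back reaction follows from the equilibrium constant (K = 0.560, k = 1.10 L mol⁻¹ min⁻¹, Ea = 69.0 kJ mol⁻¹, ΔH = 8.00 kJ mol⁻¹)
    (constants at 20 °C)

The neighbour with the same charge, read at 2.0 h, lies on the same curve: the level plus the gap at 1.00 h, shrunk by its half-life, gives 25.6%. The computed value there is 26.4%.

(The numbers in the tables were computed for substances that don't exist; noise was put on by code.)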